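(The earlier runs and the new flask stem from a simulated flask with made-up constants; scatter was added.)

| flask | starting material | protic impurity | remark | time |
|---|---|---|---|---|
| elm | 1 M | 0.15 M | run made earlier |  |
| alder | 2.2 M | 0.15 M | run made earlier |  |
| cedar | 1.5 M | 0.22 M | run made earlier |  |
| flask | 1.5 M | 0.150 M |  | 4.0 h |

| run | time / h | target / % |
|---|---|---|
| elm | 0.333 | 18 |
| elm | 1.00 | 23 |
| elm | 2.00 | 20 |
| elm | 3.00 | 17 |
| elm | 4.00 | 13 |
| alder | 0.333 | 21 |
| alder | 0.667 | 24 |
| alder | 1.00 | 25 |
| alder | 2.00 | 21 |
| alder | 4.00 | 16 |
| cedar | 0.333 | 18 |
| cedar | 0.667 | 22 |
| cedar | 1.00 | 27 |
| cedar | 2.00 | 18 |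
| cedar | 4.00 | 13 |

(standard deviation of a reading: 1.5 percentage points)

- amount of target in percent of the starting material charged, at 25 min, 80 min, 2.5 h and 4.0 h

- on the list of suspects stand: starting material <-> target; target <-> isomer of the product; isomer of the product <-> starting material; target -> over-reaction product; starting material + protic impurity -> quenched substrate

- A small charge of protic impurity gives my first number. I assume it takes starting material one for one and early, as the limiting reagent of that quench. The usable fraction of the charge is then 90.0% in this flask, against 85.0% in elm, 93.2% in alder and 85.3% in cedar.

- My objection is that the readings are of target, not of quenched substrate. But at 1.00 h elm's target over alder's reads 0.920, and their usable fractions stand at 0.912, so I keep the assumption, knowing that each reading carries its scatter.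

- Next I divide the readings by the usable fraction and solve the falling end. Averaged over the three runs, target per usable charge reads 28.5% at 1.00 h and 15.9% at 4.00 h. The late half-life of target, the time in which target per usable charge halves after its peak, therefore reads 3.56 h.

- Yet the first of those readings lies near the peak, so the fall may not be a single decay from there. For target per usable charge, the late half-life gives 23.5% at 2.00 h, and the runs average 22.4%, a gap smaller than the scatter of one reading, 1.5 percentage points, so I keep it.

- For this flask I multiply by its usable fraction and reckon target at 24.0% of the charge at 80 min, 19.2% at 2.5 h and 14.3% at 4.0 h.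

- The rising end I join by a straight line between the mean first and second readings, which gives 20.4% at 25 min. The curve bends over there, so I expect this chord to read low.

- The forecast, which differs slightly from mine, gives 21%, 23.5%, 19% and 14.5%, holding that “the usable fraction is what matters”, and the flask gives 22.2%, 24.3%, 19.4% and 14.4%.

    starting material ⇌ target (K = 0.840, k = 0.0140 /min)
    target ⇌ isomer of the product (K = 0.590, k = 0.0630 /min)
    isomer of the product ⇌ starting material (k = 0.0470 /min)
    target → over-reaction product (k = 0.00990 /min)
    starting material + protic impurity → quenched substrate (k = 3.60 /M/min)

- In this flask the protic impurity stood at 0% of its charge by 0.400 h, with 10.0% of the starting material as quenched substrate and 21.8% as target. Carrying this flask's target of 19.4% at 2.5 h forward by the late half-life gives 14.5% at 4.0 h, against 14.4%. In elm, the same half-life gives 16.4% at 3.00 h, where the reading is 17%. Meanwhile this flask's target kept passing to over-reaction product, with the mid-point of that turnover at 1.81 h and 46.9% of the charge gone that way by 4.0 h.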